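**Retrosynthetic overview**

1. Target 18 ⇐ silyl-protected triol 14 (O-5 acetylation, double tigloylation, desilylation) ⇐ enone acetonide 11 (bulky-hydride reduction sets C1; a lipase resolution fixes the absolute configuration, because the cycloaddition is racemic).
2. Enone 11 ⇐ CO2-bridged lactone 9: cleaving the enol acetate triggers β-elimination of the bridging carboxylate from C3 and decarboxylation at C6, so the lactone bridge is a temporary ring that leaves no trace.
3. Lactone 9 ⇐ 4-acetoxy-3-isopropyl-6-(silyloxymethyl)-2-pyrone 7 + 2,2-dimethyl-1,3-dioxole 8: a dearomatising [4+2] cycloaddition forms C3–C4 and C5–C6 of the target ring and brings in the cis-4,5-diol.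
4. Enabling feature: in the cyclohexene ring the C1 oxygen sits between C6 (isopropyl) and C2=C3 (CH2OH on C3), with C3 and C6 para to each other. At the C1-ketone level this C6–C1(=O)–C2=C3 array is what a 4-oxy-2-pyrone leaves when its lactone bridge (pyrone O1–C2) across those two carbons is expelled, and C4–C5 is a cis-enediol dienophile.
5. Ring order: pyrone ring (dianion acylation, lactonisation) → bicyclo[2.2.2] lactone (key step, carbocycle closed) → bridge removed to give the cyclohexenone.

Key step: step 5

Remark: 2,2-dimethyl-1,3-dioxole (8) is taken as purchasable; compounds 9–12 are racemic and their SMILES show the enantiomer carried on to 18; carbocycles are numbered as in the target (C1 carbinol or carbonyl carbon, C2=C3 with CH2O on C3, C4 and C5 oxygenated, C6 bearing isopropyl).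

**Step 1**
Reactants: 1 methyl glycolate
Product: 2 methyl 2-[(tert-butyldiphenylsilyl)oxy]acetate
Conditions: TBDPSCl, imidazole, CH2Cl2, 0 °C to rt
Reagents that add atoms: tert-butyl(chloro)diphenylsilane CC(C)(C)[Si](Cl)(c1ccccc1)c1ccccc1
Why: Imidazole-promoted silylation of a primary alcohol; the TBDPS ether should survive base, hydride and aqueous acid and is removed by fluoride at the end.

**Step 2**
Reactants: 3 ethyl 2-acetyl-3-methylbutanoate (ethyl 2-isopropylacetoacetate); 2 methyl 2-[(tert-butyldiphenylsilyl)oxy]acetate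
Product: 5 ethyl 6-[(tert-butyldiphenylsilyl)oxy]-3,5-dioxo-2-(propan-2-yl)hexanoate, via dilithium dianion 4 (not isolated)
Conditions: 3 (2 equiv), LiN(i-Pr)2 (4.2 equiv), THF, −78 to 0 °C; then 2 (1 equiv), −78 to 0 °C; AcOH quench
Reagents that add atoms: none
Why: γ-Acylation (Claisen condensation) of a β-keto ester dianion, in which the terminal carbanion is the more reactive site and the second equivalent of dianion takes up the acidic proton of the tricarbonyl product.

**Step 3**
Reactants: 5 ethyl 6-[(tert-butyldiphenylsilyl)oxy]-3,5-dioxo-2-(propan-2-yl)hexanoate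
Product: 6 6-{[(tert-butyldiphenylsilyl)oxy]methyl}-4-hydroxy-3-(propan-2-yl)-2H-pyran-2-one
Conditions: DBU (0.3 equiv), toluene, 100 °C
Reagents that add atoms: none
Why: Base-mediated lactonisation of a 3,5-dioxo ester through the C5 enol oxygen, the standard triketide-to-4-hydroxy-2-pyrone cyclisation, driven by loss of ethanol and aromatisation.

**Step 4**
Reactants: 6 6-{[(tert-butyldiphenylsilyl)oxy]methyl}-4-hydroxy-3-(propan-2-yl)-2H-pyran-2-one
Product: 7 6-{[(tert-butyldiphenylsilyl)oxy]methyl}-2-oxo-3-(propan-2-yl)-2H-pyran-4-yl acetate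
Conditions: Ac2O, Et3N, DMAP (cat.), CH2Cl2, 0 °C
Reagents that add atoms: acetic anhydride CC(=O)OC(C)=O
Why: O-Acylation of the vinylogous acid (C3 is blocked by isopropyl, so no O-to-C acyl shift); the enol acetate makes the pyrone more electron-poor and is the masked C1 ketone.

**Step 5**
Reactants: 7 6-{[(tert-butyldiphenylsilyl)oxy]methyl}-2-oxo-3-(propan-2-yl)-2H-pyran-4-yl acetate; 8 2,2-dimethyl-1,3-dioxole
Product: 9 racemic CO2-bridged cycloadduct, a 5-acetoxy-1-(silyloxymethyl)-4-isopropyl-2-oxabicyclo[2.2.2]oct-5-en-3-one with a cis-fused 2,2-dimethyl-1,3-dioxolane on C7/C8 (endo and exo isomers)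
Conditions: 8 (5 equiv), CH2Cl2 (trace Et3N), 13 kbar, 40 °C, 72 h
Reagents that add atoms: none
Why: A concerted, asynchronous inverse-electron-demand [4+2] cycloaddition in which the pyrone C3=C4–C5=C6 unit is the diene and the electron-rich enediol ether the dienophile, so that pyrone C6 and C3 each bond to one CH–O carbon, which are C3–C4 and C5–C6 of the target ring. The closest known reaction type is the high-pressure Diels–Alder reaction of 2-pyrones with enol ethers and 1,3-dioxoles, which gives isolable CO2-bridged 2-oxabicyclo[2.2.2]octenones. The carbocycle is closed by an intermolecular [4+2] that is suprafacial on both partners, while the pyrone lactone becomes the two-atom bridge and the heteroarene is dearomatised. The oxygens on C4 and C5 are cis because the cyclic Z-alkene adds suprafacially; the two bridgeheads are fixed by the bridge and lose their stereochemistry in step 6 (C3 becomes sp2, C6 is re-set), so endo and exo adducts converge on one racemic enone. No regiochemistry is needed because the dienophile is symmetrical; what is needed is retention of the bridge, which pressure at 40 °C should secure by accelerating the addition without the heat that expels CO2. The ring carbonyl and the 4-acetoxy group make the pyrone the electron-poor partner, so a second addition of the electron-rich dioxole is not expected.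

**Step 6**
Reactants: 9 racemic CO2-bridged cycloadduct
Product: 11 racemic 3-{[(tert-butyldiphenylsilyl)oxy]methyl}-4,5-(isopropylidenedioxy)-6-isopropylcyclohex-2-en-1-one (O-4/O-5 cis, isopropyl trans to O-5), via β-keto acid 10 (not isolated)
Conditions: K2CO3 (1.5 equiv), MeOH, 0 °C; then AcOH (pH 5), 40 °C; then Et3N, rt
Reagents that add atoms: none
Why: Methanolysis of the enol acetate releases the C1 enolate, which expels the bridgehead carboxylate from C3 (E1cB) to give the C2=C3 enone; the resulting β-keto acid loses CO2 on acidification, and Et3N in methanol should equilibrate C6 to the isomer with isopropyl on the convex face, trans to O-5, since reprotonation in methanol outpaces loss of the poor alkoxide leaving group at C5.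

**Step 7**
Reactants: 11 racemic enone acetonide
Product: 12 racemic 3-{[(tert-butyldiphenylsilyl)oxy]methyl}-4,5-(isopropylidenedioxy)-6-isopropylcyclohex-2-en-1-ol (1-OH cis to isopropyl)
Conditions: LiBH(s-Bu)3, THF, −78 °C; then H2O
Reagents that add atoms: none
Why: 1,2-Reduction by a bulky trialkylborohydride (the β-carbon is fully substituted, so conjugate reduction is disfavoured) from the equatorial direction, anti to the adjacent pseudoequatorial isopropyl group, should give the axial alcohol cis to isopropyl, as with 2-alkylcyclohexanones and piperitone-type enones.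

**Step 8**
Reactants: 12 racemic allylic alcohol
Product: 13 (1S)-3-{[(tert-butyldiphenylsilyl)oxy]methyl}-4,5-(isopropylidenedioxy)-6-isopropylcyclohex-2-en-1-ol, single enantiomer with the configuration of 18 at C4, C5 and C6
Conditions: Burkholderia cepacia lipase (immobilised), vinyl acetate, t-BuOMe, 30 °C, stopped just past half conversion
Reagents that add atoms: none
Why: Lipase-catalysed kinetic resolution by irreversible transesterification; by Kazlauskas' rule the enzyme should acylate the (1R)-carbinol (large group the isopropyl-bearing C6 side, medium group the vinylic C2), leaving the (1S)-alcohol, as in lipase resolutions of piperitols and menthol isomers.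

**Step 9**
Reactants: 13 (1S)-alcohol acetonide
Product: 14 (1S)-configured 3-{[(tert-butyldiphenylsilyl)oxy]methyl}-6-isopropylcyclohex-2-ene-1,4,5-triol (4-OH/5-OH cis, 5-OH trans to isopropyl, 1-OH cis to isopropyl)
Conditions: AcOH/H2O (4:1), 45 °C
Reagents that add atoms: none
Why: Acid hydrolysis of the cis-dioxolane; the TBDPS ether and the allylic alcohol should tolerate aqueous acetic acid.

**Step 10**
Reactants: 14 silyl-protected triol
Product: 16 5-O-acetate of 14 (free 1-OH and 4-OH), via stannylene acetal 15 (not isolated)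
Conditions: Bu2SnO, MeOH, reflux; evaporate; then AcCl (1.05 equiv), CH2Cl2, 0 °C
Reagents that add atoms: acetyl chloride CC(Cl)=O; dibutyltin oxide CCCC[Sn](=O)CCCC (its atoms stay only in 15)
Why: Stannylene-directed monoacylation: Bu2SnO engages only the cis-vicinal 4,5-diol and the acid chloride should react at the equatorial O-5 (O-4 is pseudoaxial and flanked by the silyloxymethyl-bearing C3), while the isolated, hindered 1-OH is not activated.

**Step 11**
Reactants: 16 5-O-acetate
Product: 17 1,4-bis-O-[(E)-2-methylbut-2-enoyl] derivative of 16 (TBDPS ether of the target)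
Conditions: (E)-2-methylbut-2-enoyl chloride (3 equiv), pyridine, DMAP (cat.), CH2Cl2, 0 to 40 °C
Reagents that add atoms: (E)-2-methylbut-2-enoyl chloride (tigloyl chloride) C/C=C(\C)C(Cl)=O
Why: DMAP-catalysed acylation of both remaining secondary alcohols; the tiglate is the stable E isomer so the geometry is kept, and the equatorial 5-acetate is the thermodynamically placed ester, which limits acetyl migration.

**Step 12**
Reactants: 17 TBDPS ether of the target
Product: 18 (1S,4S,5R,6S)-5-acetoxy-3-(hydroxymethyl)-6-isopropylcyclohex-2-ene-1,4-diyl bis[(E)-2-methylbut-2-enoate] (CNP0169590.1)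
Conditions: HF·pyridine, pyridine, THF, 0 °C to rt
Reagents that add atoms: none
Why: Fluoride cleavage of the silyl ether under buffered, weakly acidic conditions, which should avoid acyl migration to the freed primary hydroxyl.

**Compound list**

1 | methyl glycolate | COC(=O)CO | starting material
2 | methyl 2-[(tert-butyldiphenylsilyl)oxy]acetate | COC(=O)CO[Si](c1ccccc1)(c1ccccc1)C(C)(C)C | intermediate
3 | ethyl 2-acetyl-3-methylbutanoate (ethyl 2-isopropylacetoacetate) | CCOC(=O)C(C(C)C)C(C)=O | starting material
4 | dilithium C2/C4 dianion of 3 (not isolated) | [Li+].[Li+].CCOC(=O)[C-](C(C)C)C(=O)[CH2-] | intermediate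
5 | ethyl 6-[(tert-butyldiphenylsilyl)oxy]-3,5-dioxo-2-(propan-2-yl)hexanoate | CCOC(=O)C(C(C)C)C(=O)CC(=O)CO[Si](c1ccccc1)(c1ccccc1)C(C)(C)C | intermediate
6 | 6-{[(tert-butyldiphenylsilyl)oxy]methyl}-4-hydroxy-3-(propan-2-yl)-2H-pyran-2-one | CC(C)C1=C(O)C=C(CO[Si](c2ccccc2)(c2ccccc2)C(C)(C)C)OC1=O | intermediate
7 | 6-{[(tert-butyldiphenylsilyl)oxy]methyl}-2-oxo-3-(propan-2-yl)-2H-pyran-4-yl acetate | CC(C)C1=C(OC(C)=O)C=C(CO[Si](c2ccccc2)(c2ccccc2)C(C)(C)C)OC1=O | intermediate
8 | 2,2-dimethyl-1,3-dioxole | CC1(C)OC=CO1 | starting material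
9 | racemic CO2-bridged cycloadduct: 5-acetoxy-1-{[(tert-butyldiphenylsilyl)oxy]methyl}-4-isopropyl-2-oxabicyclo[2.2.2]oct-5-en-3-one with a cis-fused 2,2-dimethyl-1,3-dioxolane on C7/C8 (endo isomer shown, dioxolane syn to C5=C6; exo isomer also expected) | CC(C)[C@]12C(=O)O[C@](CO[Si](c3ccccc3)(c3ccccc3)C(C)(C)C)(C=C1OC(C)=O)[C@@H]1OC(C)(C)O[C@@H]12 | intermediate
10 | racemic β-keto acid: 3-{[(tert-butyldiphenylsilyl)oxy]methyl}-4,5-(isopropylidenedioxy)-6-isopropyl-1-oxocyclohex-2-ene-6-carboxylic acid (not isolated) | CC(C)[C@]1(C(O)=O)C(=O)C=C(CO[Si](c3ccccc3)(c3ccccc3)C(C)(C)C)[C@@H]2OC(C)(C)O[C@H]12 | intermediate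
11 | racemic 3-{[(tert-butyldiphenylsilyl)oxy]methyl}-4,5-(isopropylidenedioxy)-6-isopropylcyclohex-2-en-1-one (O-4/O-5 cis, isopropyl trans to O-5) | O=C1C=C(CO[Si](c3ccccc3)(c3ccccc3)C(C)(C)C)[C@@H]2OC(C)(C)O[C@@H]2[C@H]1C(C)C | intermediate
12 | racemic 3-{[(tert-butyldiphenylsilyl)oxy]methyl}-4,5-(isopropylidenedioxy)-6-isopropylcyclohex-2-en-1-ol (1-OH cis to isopropyl) | O[C@H]1C=C(CO[Si](c3ccccc3)(c3ccccc3)C(C)(C)C)[C@@H]2OC(C)(C)O[C@@H]2[C@H]1C(C)C | intermediate
13 | (1S)-enantiomer of 12, enantiopure | O[C@H]1C=C(CO[Si](c3ccccc3)(c3ccccc3)C(C)(C)C)[C@@H]2OC(C)(C)O[C@@H]2[C@H]1C(C)C | intermediate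
14 | (1S)-configured 3-{[(tert-butyldiphenylsilyl)oxy]methyl}-6-isopropylcyclohex-2-ene-1,4,5-triol (4-OH/5-OH cis, 5-OH trans to isopropyl, 1-OH cis to isopropyl) | O[C@H]1C=C(CO[Si](c3ccccc3)(c3ccccc3)C(C)(C)C)[C@H](O)[C@H](O)[C@H]1C(C)C | intermediate
15 | 4,5-O-dibutylstannylene acetal of 14 (not isolated) | O[C@H]1C=C(CO[Si](c3ccccc3)(c3ccccc3)C(C)(C)C)[C@@H]2O[Sn](CCCC)(CCCC)O[C@@H]2[C@H]1C(C)C | intermediate
16 | 5-O-acetate of 14 | O[C@H]1C=C(CO[Si](c3ccccc3)(c3ccccc3)C(C)(C)C)[C@H](O)[C@H](OC(C)=O)[C@H]1C(C)C | intermediate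
17 | 5-acetoxy-3-{[(tert-butyldiphenylsilyl)oxy]methyl}-6-isopropylcyclohex-2-ene-1,4-diyl bis[(E)-2-methylbut-2-enoate], configuration as in 18 | C/C=C(\C)C(=O)O[C@H]1C=C(CO[Si](c3ccccc3)(c3ccccc3)C(C)(C)C)[C@H](OC(=O)/C(C)=C/C)[C@H](OC(C)=O)[C@H]1C(C)C | intermediate
18 | (1S,4S,5R,6S)-5-acetoxy-3-(hydroxymethyl)-6-isopropylcyclohex-2-ene-1,4-diyl bis[(E)-2-methylbut-2-enoate] | C/C=C(\C)C(=O)O[C@H]1C=C(CO)[C@H](OC(=O)/C(C)=C/C)[C@H](OC(C)=O)[C@H]1C(C)C | target

**Summary**

Total step count: 12. Longest linear sequence: 12 steps (1 to 18 through steps 1–12; 3 enters at step 2 and 8 at step 5).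

Steps most likely to fail:

- **Step 5.** The pyrone is substituted at both diene termini and only moderately electron-poor, so the cycloaddition may be too slow even under pressure, or the adduct may lose CO2 before it is isolated. The fallback removes the bridge by cycloreversion instead of elimination. Setting out from 7, heating with excess 8 neat in a sealed tube at about 140 °C with a trace of base should give, by cycloaddition and loss of CO2 from 9 in the same flask, the racemic dienyl acetate 2-acetoxy-1-isopropyl-4-(silyloxymethyl)-5,6-cis-(isopropylidenedioxy)cyclohexa-1,3-diene F1. This electron-rich diene is mismatched with the electron-rich dioxole, so a second addition is not expected. Methanolysis of F1 (K2CO3, MeOH) gives the cross-conjugated dienolate, and protonation at C6 under equilibrating conditions returns to the route at 11.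

- **Step 8.** Enzymatic acylation of a hindered axial alcohol may be slow or poorly enantioselective. The fallback is a resolution through covalent diastereomers. Setting out from racemic 12, esterification with (S)-2-methoxy-2-phenylacetic acid (DCC, DMAP cat., CH2Cl2, 0 °C) gives the (S)-O-methylmandelate of the (1S)-alcohol F2 and the (S)-O-methylmandelate of the (1R)-alcohol F3, which should be separable by chromatography or crystallisation. Methanolysis of F2 (K2CO3, MeOH) returns to the route at 13.

- **Step 10.** Acetylation may occur at the wrong hydroxyl of the cis-diol, or the acetyl group may migrate between O-4 and O-5. The fallback differentiates the two oxygens by ring size, not by relative reactivity. Setting out from 13, tigloylation of O-1 (tigloyl chloride, pyridine, DMAP) gives the 1-O-tiglate acetonide silyl ether F4. HCl in MeOH (from AcCl) removes both the acetonide and the silyl ether to give the 1-O-tiglate triol F5. t-Bu2Si(OTf)2 with 2,6-lutidine bridges the primary and C4 hydroxyls, as O-5 cannot be reached, to give the six-membered di-tert-butylsilylene F6. Ac2O/pyridine acetylates the only free hydroxyl to give the 5-O-acetyl silylene F7. HF·pyridine removes the silylene to give the 5-O-acetyl-1-O-tiglate diol F8. TBDPSCl/imidazole silylates the primary alcohol selectively to give the 4-hydroxy silyl ether F9, and tigloylation of O-4 returns to the route at 17.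

**Further compounds**

F1 | step 5 | racemic 2-acetoxy-1-isopropyl-4-{[(tert-butyldiphenylsilyl)oxy]methyl}-5,6-cis-(isopropylidenedioxy)cyclohexa-1,3-diene | CC(C)C1=C(OC(C)=O)C=C(CO[Si](c3ccccc3)(c3ccccc3)C(C)(C)C)[C@@H]2OC(C)(C)O[C@H]12
F2 | step 8 | (S)-2-methoxy-2-phenylacetate of the (1S)-alcohol 13 | CO[C@H](C(=O)O[C@H]1C=C(CO[Si](c3ccccc3)(c3ccccc3)C(C)(C)C)[C@@H]2OC(C)(C)O[C@@H]2[C@H]1C(C)C)c1ccccc1
F3 | step 8 | (S)-2-methoxy-2-phenylacetate of the (1R)-enantiomer of 13 | CO[C@H](C(=O)O[C@@H]1C=C(CO[Si](c3ccccc3)(c3ccccc3)C(C)(C)C)[C@H]2OC(C)(C)O[C@H]2[C@@H]1C(C)C)c1ccccc1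
F4 | step 10 | 1-O-[(E)-2-methylbut-2-enoyl] derivative of 13 | C/C=C(\C)C(=O)O[C@H]1C=C(CO[Si](c3ccccc3)(c3ccccc3)C(C)(C)C)[C@@H]2OC(C)(C)O[C@@H]2[C@H]1C(C)C
F5 | step 10 | 4,5-dihydroxy-3-(hydroxymethyl)-6-isopropylcyclohex-2-en-1-yl (E)-2-methylbut-2-enoate, configuration as in 18 | C/C=C(\C)C(=O)O[C@H]1C=C(CO)[C@H](O)[C@H](O)[C@H]1C(C)C
F6 | step 10 | di-tert-butylsilylene of F5 bridging the primary oxygen and O-4 (free 5-OH) | C/C=C(\C)C(=O)O[C@H]1C=C2CO[Si](C(C)(C)C)(C(C)(C)C)O[C@@H]2[C@H](O)[C@H]1C(C)C
F7 | step 10 | 5-O-acetate of F6 | C/C=C(\C)C(=O)O[C@H]1C=C2CO[Si](C(C)(C)C)(C(C)(C)C)O[C@@H]2[C@H](OC(C)=O)[C@H]1C(C)C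
F8 | step 10 | 5-acetoxy-4-hydroxy-3-(hydroxymethyl)-6-isopropylcyclohex-2-en-1-yl (E)-2-methylbut-2-enoate, configuration as in 18 | C/C=C(\C)C(=O)O[C@H]1C=C(CO)[C@H](O)[C@H](OC(C)=O)[C@H]1C(C)C
F9 | step 10 | primary TBDPS ether of F8 (free 4-OH) | C/C=C(\C)C(=O)O[C@H]1C=C(CO[Si](c3ccccc3)(c3ccccc3)C(C)(C)C)[C@H](O)[C@H](OC(C)=O)[C@H]1C(C)C
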